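**Retrosynthetic overview**
1. Target ⇐ bis-O-sulfation of hydroquinone 35 ⇐ oxidative unmasking of 4-methoxyphenol 33 ⇐ alkyne hydrogenation ⇐ alkynylcerium union of decalin alkyne 16 with oxepane ketone 30.
2. Key step: the hydroquinone ring is grown on the terpenoid ynone 12 by a 2-methoxyfuran Diels–Alder cycloaddition with ring-opening aromatisation; the aryl ketone is then reduced to ArCH2.
3. Decalin 16 (C4, C5, C10 bought) from dehydroandrographolide: C3 deoxygenation, double ozonolysis, C19 to alkyne, methyl addition with carbonyl transposition to the C8=C9 enal.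
4. Ketone 30 from (S)-carvone: α′-alkylation then methylation (quaternary carbon), Criegee C-to-O exchange with retention, cationic etherification, convex-face hydrogenation.
5. Ring order: decalin and cyclohexenone bought; oxepane (etherification); hydroquinone (cycloaddition).

Assumption: the target is made as the free bis(hydrogen sulfate) drawn; decalin carbons carry ent-labdane numbers (C17 = 8-CH3, C18 = 4β-CH3, C19 = 4α-carbon, C20 = 10α-CH3, 5β-H throughout), the oxepane bicycle carries 1-benzoxepine numbers.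

**Route**

Step 1
Reactants: 1 dehydroandrographolide
Product: 2 3,19-O-thiocarbonyl-dehydroandrographolide
Conditions: 1,1′-thiocarbonyldiimidazole (1.3 equiv), DMAP (cat.), toluene, 80 °C
Reagents that add atoms: 1,1′-thiocarbonyldiimidazole, S=C(n1ccnc1)n1ccnc1
Why: Only the 3-OH and the 19-CH2OH are free and 1,3-related on ring A, so thiocarbonyl transfer closes the six-membered cyclic thionocarbonate; no stereocenter is touched.

Step 2
Reactants: 2 3,19-O-thiocarbonyl-dehydroandrographolide
Product: 4 3-deoxydehydroandrographolide, via stannyl thiolcarbonate 3 (not isolated)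
Conditions: Bu3SnH (1.5 equiv), AIBN (0.1 equiv), toluene, 110 °C; then aq. NaHCO3, rt
Reagents that add atoms: none
Why: Barton–McCombie deoxygenation of a cyclic thionocarbonate, in which the radical adduct fragments to the secondary C3 radical rather than the primary C19 radical and hydrolysis returns the 19-OH; C4, C5, C9 and C10 are unchanged.

Step 3
Reactants: 4 3-deoxydehydroandrographolide
Product: 5 (Z)-11,19-dihydroxy-12,13,14,15,16,17-hexanor-ent-labd-9(11)-en-8-one
Conditions: O3, CH2Cl2/MeOH (4:1), −78 °C to persistent blue; then Me2S, −78 °C → rt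
Reagents that add atoms: ozone, [O-][O+]=O
Why: Exhaustive ozonolysis deliberately cleaves both the exocyclic C8=C17 and the C11=C12 alkene, so no selectivity between them is needed, and the 8-keto-11-aldehyde is obtained as its chelated hydroxymethylene tautomer; C9 becomes sp2 and C4, C5, C10 are untouched.

Step 4
Reactants: 5 (Z)-11,19-dihydroxy-12,13,14,15,16,17-hexanor-ent-labd-9(11)-en-8-one
Product: 6 (E)-19-hydroxy-11-methoxy-12,13,14,15,16,17-hexanor-ent-labd-9(11)-en-8-one
Conditions: Me2SO4 (1.2 equiv), K2CO3, acetone, rt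
Reagents that add atoms: dimethyl sulfate, COS(=O)(=O)OC
Why: O-alkylation of the acidic vinylogous acid by a hard electrophile gives the vinylogous ester needed for a Stork–Danheiser-type transposition, while the neutral neopentyl 19-OH does not react.

Step 5
Reactants: 6 (E)-19-hydroxy-11-methoxy-12,13,14,15,16,17-hexanor-ent-labd-9(11)-en-8-one
Product: 7 (E)-11-methoxy-8-oxo-12,13,14,15,16,17-hexanor-ent-labd-9(11)-en-19-al
Conditions: Dess–Martin periodinane (1.3 equiv), CH2Cl2, 0 °C → rt
Reagents that add atoms: none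
Why: Dess–Martin oxidation of the only hydroxyl gives the α-quaternary C19 aldehyde, which cannot enolise, so C4 cannot epimerise.

Step 6
Reactants: 7 (E)-11-methoxy-8-oxo-12,13,14,15,16,17-hexanor-ent-labd-9(11)-en-19-al
Product: 8 (E)-4α-ethynyl-11-methoxy-12,13,14,15,16,17,19-heptanor-ent-labd-9(11)-en-8-one
Conditions: dimethyl (1-diazo-2-oxopropyl)phosphonate (1.5 equiv), K2CO3, MeOH, 0 °C → rt
Reagents that add atoms: dimethyl (1-diazo-2-oxopropyl)phosphonate, COP(=O)(OC)C(=[N+]=[N-])C(C)=O
Why: Ohira–Bestmann (Seyferth–Gilbert) homologation turns the aldehyde into the terminal alkyne C19≡C1′ under mild base that the vinylogous methyl ester tolerates (methoxide exchange is degenerate); no stereocenter is involved.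

Step 7
Reactants: 8 (E)-4α-ethynyl-11-methoxy-12,13,14,15,16,17,19-heptanor-ent-labd-9(11)-en-8-one
Product: 10 (4aR,5R,8aR)-5-ethynyl-2,5,8a-trimethyl-3,4,4a,5,6,7,8,8a-octahydronaphthalene-1-carbaldehyde, via tertiary carbinol 9 (not isolated)
Conditions: MeLi (2.3 equiv), THF, −78 → −20 °C; then 1 M HCl, THF, rt
Reagents that add atoms: methyllithium, [Li]C
Why: Methyllithium adds 1,2 to the vinylogous ester carbonyl (one equivalent only deprotonates the alkyne) and acid expels methanol in a Stork–Danheiser transposition, which installs the C8 methyl and locks the tetrasubstituted C8=C9 alkene in conjugation with the C11 aldehyde.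

Step 8
Reactants: 10 (4aR,5R,8aR)-5-ethynyl-2,5,8a-trimethyl-3,4,4a,5,6,7,8,8a-octahydronaphthalene-1-carbaldehyde
Product: 11 1-[(4aR,5R,8aR)-5-ethynyl-2,5,8a-trimethyl-3,4,4a,5,6,7,8,8a-octahydronaphthalen-1-yl]prop-2-yn-1-ol (carbinol epimers)
Conditions: HC≡CMgBr (3 equiv), THF, 0 °C → rt; water
Reagents that add atoms: ethynylmagnesium bromide, C#C[Mg]Br
Why: 1,2-Addition of the small alkynyl Grignard reagent to the hindered enal; the new C11 carbinol center is irrelevant because it is oxidised next.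

Step 9
Reactants: 11 1-[(4aR,5R,8aR)-5-ethynyl-2,5,8a-trimethyl-3,4,4a,5,6,7,8,8a-octahydronaphthalen-1-yl]prop-2-yn-1-ol
Product: 12 1-[(4aR,5R,8aR)-5-ethynyl-2,5,8a-trimethyl-3,4,4a,5,6,7,8,8a-octahydronaphthalen-1-yl]prop-2-yn-1-one
Conditions: MnO2 (activated, 15 equiv), CH2Cl2, rt
Reagents that add atoms: none
Why: MnO2 oxidises only the doubly activated (allylic and propargylic) alcohol, giving the ynone dienophile.

Step 10
Reactants: 12 1-[(4aR,5R,8aR)-5-ethynyl-2,5,8a-trimethyl-3,4,4a,5,6,7,8,8a-octahydronaphthalen-1-yl]prop-2-yn-1-one; 13 2-methoxyfuran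
Product: 15 [(4aR,5R,8aR)-5-ethynyl-2,5,8a-trimethyl-3,4,4a,5,6,7,8,8a-octahydronaphthalen-1-yl](5-hydroxy-2-methoxyphenyl)methanone, via oxanorbornadiene adduct 14 (not isolated)
Conditions: 13 (3 equiv), toluene, 25 → 50 °C; then silica gel
Reagents that add atoms: none
Why: Diels–Alder [4+2] cycloaddition of the electron-rich furan to the ynone (the unactivated C4 alkyne is inert), with furan C5 bonding to the alkyne terminus, gives a 1-methoxy-7-oxanorbornadiene whose oxygen bridge opens and aromatises, so the hydroquinone ring is created as its mono-methyl ether with the acyl group next to OMe; the new ring is achiral.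

Step 11
Reactants: 15 [(4aR,5R,8aR)-5-ethynyl-2,5,8a-trimethyl-3,4,4a,5,6,7,8,8a-octahydronaphthalen-1-yl](5-hydroxy-2-methoxyphenyl)methanone
Product: 16 3-{[(4aR,5R,8aR)-5-ethynyl-2,5,8a-trimethyl-3,4,4a,5,6,7,8,8a-octahydronaphthalen-1-yl]methyl}-4-methoxyphenol
Conditions: LiAlH4 (3 equiv), AlCl3 (1 equiv), Et2O, 0 °C → rt; dilute HCl work-up
Reagents that add atoms: none
Why: Mixed-hydride (chloroalane) reduction takes the aryl ketone through the benzylic–allylic cation to the methylene group, hydride entering at the less hindered benzylic carbon so the double bond stays at C8=C9.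

Step 12
Reactants: 17 ethyl 4-bromobutanoate
Product: 19 [(5-bromo-2-methylpentan-2-yl)oxy]triethylsilane, via bromomagnesium alkoxide 18 (not isolated)
Conditions: MeMgBr (2.1 equiv), Et2O, −20 → 0 °C; then Et3SiOTf (1.1 equiv), 0 °C; water
Reagents that add atoms: methylmagnesium bromide, C[Mg]Br; triethylsilyl trifluoromethanesulfonate, CC[Si](CC)(CC)OS(=O)(=O)C(F)(F)F
Why: Double Grignard addition to the ester gives the tertiary alkoxide, which is silylated in the same flask before it can close to 2,2-dimethyltetrahydrofuran; no stereocenter.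

Step 13
Reactants: 19 [(5-bromo-2-methylpentan-2-yl)oxy]triethylsilane
Product: 20 triethyl[(5-iodo-2-methylpentan-2-yl)oxy]silane
Conditions: NaI (3 equiv), acetone, reflux
Reagents that add atoms: sodium iodide, [Na+].[I-]
Why: Finkelstein exchange gives the iodide needed for clean enolate alkylation.

Step 14
Reactants: 21 (S)-carvone; 20 triethyl[(5-iodo-2-methylpentan-2-yl)oxy]silane
Product: 23 (5S,6RS)-2-methyl-6-[4-methyl-4-(triethylsilyloxy)pentyl]-5-(prop-1-en-2-yl)cyclohex-2-en-1-one, via lithium dienolate 22 (not isolated)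
Conditions: LiN(iPr)2 (1.1 equiv), THF, −78 °C; then 20 (1.3 equiv), DMPU, −78 → −10 °C
Reagents that add atoms: none
Why: Kinetic α′-deprotonation of carvone gives the cross-conjugated dienolate, which is alkylated at C6 by the primary iodide (SN2); the C6 epimer ratio is irrelevant because C6 is enolised again.

Step 15
Reactants: 23 (5S,6RS)-2-methyl-6-[4-methyl-4-(triethylsilyloxy)pentyl]-5-(prop-1-en-2-yl)cyclohex-2-en-1-one
Product: 25 (5R,6S)-2,6-dimethyl-6-[4-methyl-4-(triethylsilyloxy)pentyl]-5-(prop-1-en-2-yl)cyclohex-2-en-1-one, via lithium enolate 24 (not isolated)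
Conditions: LiN(iPr)2 (1.2 equiv), THF, −78 °C; then MeI (3 equiv), DMPU, −78 → 0 °C
Reagents that add atoms: iodomethane, CI
Why: The fully substituted enolate is methylated on the face anti to the adjacent C5 isopropenyl group (axial attack), so the side chain ends cis to isopropenyl and the quaternary center is set by the bought C5 center.

Step 16
Reactants: 25 (5R,6S)-2,6-dimethyl-6-[4-methyl-4-(triethylsilyloxy)pentyl]-5-(prop-1-en-2-yl)cyclohex-2-en-1-one
Product: 27 (1S,2S)-2,4-dimethyl-2-[4-methyl-4-(triethylsilyloxy)pentyl]-3-oxocyclohex-4-en-1-yl acetate, via methoxy hydroperoxide 26 (not isolated)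
Conditions: O3, CH2Cl2/MeOH (4:1), −78 °C, stopped when 25 is consumed; then Ac2O, Et3N, DMAP (cat.), 0 °C → rt
Reagents that add atoms: ozone, [O-][O+]=O; methanol, CO
Why: Ozone cleaves the electron-rich isopropenyl group but not the enone, and Criegee rearrangement of the acetylated methoxy hydroperoxide migrates C5 from carbon to oxygen with retention, turning the bought C5–C center into the C–O center of the oxepane.

Step 17
Reactants: 27 (1S,2S)-2,4-dimethyl-2-[4-methyl-4-(triethylsilyloxy)pentyl]-3-oxocyclohex-4-en-1-yl acetate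
Product: 29 (5aS,9aS)-2,2,5a,7-tetramethyl-3,4,5,5a,9,9a-hexahydro-1-benzoxepin-6(2H)-one, via diol 28 (not isolated)
Conditions: HCl (0.3 M, from AcCl) in MeOH, rt; evaporate; CF3SO3H (5 mol %), CH2Cl2, 0 °C → rt
Reagents that add atoms: none
Why: Acid removes the silyl ether and the acetate, and the tertiary carbocation of the side chain is trapped by the secondary hydroxyl (cationic Markovnikov etherification, reversible elimination funnels into the ether); because hydroxyl and chain are cis on adjacent carbons only the cis-fused oxepane can form.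

Step 18
Reactants: 29 (5aS,9aS)-2,2,5a,7-tetramethyl-3,4,5,5a,9,9a-hexahydro-1-benzoxepin-6(2H)-one
Product: 30 (5aS,7R,9aS)-2,2,5a,7-tetramethyloctahydro-1-benzoxepin-6(2H)-one
Conditions: H2 (1 atm), Pd/C (10 %), EtOAc, rt
Reagents that add atoms: none
Why: Heterogeneous hydrogenation adds H2 to the enone from the convex face of the cis-fused bicycle, anti to the oxepane ring, which sets C7 with its methyl on the oxepane face.

Step 19
Reactants: 16 3-{[(4aR,5R,8aR)-5-ethynyl-2,5,8a-trimethyl-3,4,4a,5,6,7,8,8a-octahydronaphthalen-1-yl]methyl}-4-methoxyphenol; 30 (5aS,7R,9aS)-2,2,5a,7-tetramethyloctahydro-1-benzoxepin-6(2H)-one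
Product: 32 propargylic tertiary alcohol (C1′ of the alkyne bonded to C6 of the benzoxepine; 6-OH cis to the ring oxygen), via dilithio species 31 (not isolated)
Conditions: n-BuLi (2.05 equiv), THF, −78 °C; anhydrous CeCl3 (1.2 equiv), −78 °C; then 30, −78 → −30 °C; aq. NH4Cl
Reagents that add atoms: none
Why: The weakly basic alkynylcerium adds to the hindered enolisable ketone without enolisation and is expected to attack equatorially from the convex face, opposite the axial oxepane oxygen, placing OH cis to the ether oxygen and the new chain cis to the angular methyl; the new center is controlled by the carvone-derived ring-fusion centers.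

Step 20
Reactants: 32 propargylic tertiary alcohol
Product: 33 4-methoxy-3-(decalinylmethyl)phenol carrying the saturated CH2CH2 link to (5aS,6R,7R,9aS)-6-hydroxy-2,2,5a,7-tetramethyldecahydro-1-benzoxepin-6-yl
Conditions: H2 (3 atm), Pd/C (10 %), EtOAc, rt
Reagents that add atoms: none
Why: Catalytic hydrogenation saturates the dialkyl alkyne to the CH2CH2 link while the tetrasubstituted C8=C9 alkene and the arene are inert.

Step 21
Reactants: 33 4-methoxyphenol with saturated link
Product: 35 hydroquinone (both phenols free), via quinone 34 (not isolated)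
Conditions: (NH4)2Ce(NO3)6 (2.2 equiv), MeCN/H2O (3:1), 0 °C; then aq. Na2S2O4, Et2O, rt
Reagents that add atoms: water, O
Why: Two-electron oxidative demethylation of the 4-methoxyphenol gives the p-quinone, which dithionite reduces in the work-up to the hydroquinone; alkene, tertiary alcohol and ether survive.

Step 22
Reactants: 35 hydroquinone
Product: 36 target bis(hydrogen sulfate)
Conditions: SO3·pyridine (4 equiv), pyridine, 0 °C → rt; H+ ion-exchange resin, 0 °C
Reagents that add atoms: sulfur trioxide–pyridine, O=S(=O)([O-])[n+]1ccccc1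
Why: Sulfur trioxide–pyridine O-sulfates the two phenols far faster than the hindered tertiary alcohol, and proton exchange delivers the bis(hydrogen sulfate).

**Compound list**

1 | dehydroandrographolide (14-deoxy-11,12-didehydroandrographolide) | C[C@@]12CC[C@H]([C@@]([C@H]1CCC(=C)[C@H]2/C=C/C1=CCOC1=O)(C)CO)O | starting material
2 | 3,19-O-thiocarbonyl-dehydroandrographolide (cyclic thionocarbonate) | C[C@@]12CC[C@H]3OC(=S)OC[C@@]3(C)[C@H]1CCC(=C)[C@H]2/C=C/C1=CCOC1=O | intermediate
3 | S-tributylstannyl O-(3-deoxydehydroandrographolid-19-yl) thiocarbonate | C[C@@]12CCC[C@@](C)(COC(=O)S[Sn](CCCC)(CCCC)CCCC)[C@H]1CCC(=C)[C@H]2/C=C/C1=CCOC1=O | intermediate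
4 | 3-deoxydehydroandrographolide (19-hydroxy-ent-labda-8(17),11E,13-trien-16,15-olide) | C[C@@]12CCC[C@@](C)(CO)[C@H]1CCC(=C)[C@H]2/C=C/C1=CCOC1=O | intermediate
5 | (Z)-11,19-dihydroxy-12,13,14,15,16,17-hexanor-ent-labd-9(11)-en-8-one | C[C@@]12CCC[C@@](C)(CO)[C@H]1CCC(=O)/C2=C\O | intermediate
6 | (E)-19-hydroxy-11-methoxy-12,13,14,15,16,17-hexanor-ent-labd-9(11)-en-8-one | C[C@@]12CCC[C@@](C)(CO)[C@H]1CCC(=O)/C2=C/OC | intermediate
7 | (E)-11-methoxy-8-oxo-12,13,14,15,16,17-hexanor-ent-labd-9(11)-en-19-al | C[C@@]12CCC[C@@](C)(C=O)[C@H]1CCC(=O)/C2=C/OC | intermediate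
8 | (E)-4α-ethynyl-11-methoxy-12,13,14,15,16,17,19-heptanor-ent-labd-9(11)-en-8-one | C[C@@]12CCC[C@@](C)(C#C)[C@H]1CCC(=O)/C2=C/OC | intermediate
9 | (E)-4α-ethynyl-11-methoxy-12,13,14,15,16,19-hexanor-ent-labd-9(11)-en-8-ol (C8 epimers) | C[C@@]12CCC[C@@](C)(C#C)[C@H]1CCC(C)(O)/C2=C/OC | intermediate
10 | (4aR,5R,8aR)-5-ethynyl-2,5,8a-trimethyl-3,4,4a,5,6,7,8,8a-octahydronaphthalene-1-carbaldehyde | CC1=C(C=O)[C@]2(C)CCC[C@@](C)(C#C)[C@H]2CC1 | intermediate
11 | 1-[(4aR,5R,8aR)-5-ethynyl-2,5,8a-trimethyl-3,4,4a,5,6,7,8,8a-octahydronaphthalen-1-yl]prop-2-yn-1-ol (carbinol epimers) | CC1=C(C(O)C#C)[C@]2(C)CCC[C@@](C)(C#C)[C@H]2CC1 | intermediate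
12 | 1-[(4aR,5R,8aR)-5-ethynyl-2,5,8a-trimethyl-3,4,4a,5,6,7,8,8a-octahydronaphthalen-1-yl]prop-2-yn-1-one | CC1=C(C(=O)C#C)[C@]2(C)CCC[C@@](C)(C#C)[C@H]2CC1 | intermediate
13 | 2-methoxyfuran | COc1ccco1 | starting material
14 | (1-methoxy-7-oxabicyclo[2.2.1]hepta-2,5-dien-2-yl) ketone of the decalin unit (Diels–Alder adduct, bridgehead epimers) | CC1=C(C(=O)C2=CC3C=CC2(OC)O3)[C@]2(C)CCC[C@@](C)(C#C)[C@H]2CC1 | intermediate
15 | [(4aR,5R,8aR)-5-ethynyl-2,5,8a-trimethyl-3,4,4a,5,6,7,8,8a-octahydronaphthalen-1-yl](5-hydroxy-2-methoxyphenyl)methanone | CC1=C(C(=O)c2cc(O)ccc2OC)[C@]2(C)CCC[C@@](C)(C#C)[C@H]2CC1 | intermediate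
16 | 3-{[(4aR,5R,8aR)-5-ethynyl-2,5,8a-trimethyl-3,4,4a,5,6,7,8,8a-octahydronaphthalen-1-yl]methyl}-4-methoxyphenol | CC1=C(Cc2cc(O)ccc2OC)[C@]2(C)CCC[C@@](C)(C#C)[C@H]2CC1 | intermediate
17 | ethyl 4-bromobutanoate | CCOC(=O)CCCBr | starting material
18 | bromomagnesium 5-bromo-2-methylpentan-2-olate | CC(C)(CCCBr)O[Mg]Br | intermediate
19 | [(5-bromo-2-methylpentan-2-yl)oxy]triethylsilane | CC[Si](CC)(CC)OC(C)(C)CCCBr | intermediate
20 | triethyl[(5-iodo-2-methylpentan-2-yl)oxy]silane | CC[Si](CC)(CC)OC(C)(C)CCCI | intermediate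
21 | (S)-(+)-carvone | CC1=CC[C@@H](CC1=O)C(C)=C | starting material
22 | lithium α′-dienolate of (S)-carvone | CC1=CC[C@H](C(C)=C)C=C1O[Li] | intermediate
23 | (5S,6RS)-2-methyl-6-[4-methyl-4-(triethylsilyloxy)pentyl]-5-(prop-1-en-2-yl)cyclohex-2-en-1-one | CC1=CC[C@H](C(C)=C)C(CCCC(C)(C)O[Si](CC)(CC)CC)C1=O | intermediate
24 | lithium enolate of 23 | CC1=CC[C@H](C(C)=C)C(CCCC(C)(C)O[Si](CC)(CC)CC)=C1O[Li] | intermediate
25 | (5R,6S)-2,6-dimethyl-6-[4-methyl-4-(triethylsilyloxy)pentyl]-5-(prop-1-en-2-yl)cyclohex-2-en-1-one | CC1=CC[C@H](C(C)=C)[C@](C)(CCCC(C)(C)O[Si](CC)(CC)CC)C1=O | intermediate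
26 | 25 with the isopropenyl group replaced by 1-hydroperoxy-1-methoxyethyl (epimers at that carbon) | CC1=CC[C@H](C(C)(OC)OO)[C@](C)(CCCC(C)(C)O[Si](CC)(CC)CC)C1=O | intermediate
27 | (1S,2S)-2,4-dimethyl-2-[4-methyl-4-(triethylsilyloxy)pentyl]-3-oxocyclohex-4-en-1-yl acetate | CC1=CC[C@H](OC(C)=O)[C@](C)(CCCC(C)(C)O[Si](CC)(CC)CC)C1=O | intermediate
28 | (5S,6S)-5-hydroxy-6-(4-hydroxy-4-methylpentyl)-2,6-dimethylcyclohex-2-en-1-one | CC1=CC[C@H](O)[C@](C)(CCCC(C)(C)O)C1=O | intermediate
29 | (5aS,9aS)-2,2,5a,7-tetramethyl-3,4,5,5a,9,9a-hexahydro-1-benzoxepin-6(2H)-one | CC1=CC[C@@H]2OC(C)(C)CCC[C@]2(C)C1=O | intermediate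
30 | (5aS,7R,9aS)-2,2,5a,7-tetramethyloctahydro-1-benzoxepin-6(2H)-one | C[C@@H]1CC[C@@H]2OC(C)(C)CCC[C@]2(C)C1=O | intermediate
31 | dilithio derivative of 16 (lithium phenoxide, lithium acetylide) | CC1=C(Cc2cc(O[Li])ccc2OC)[C@]2(C)CCC[C@@](C)(C#C[Li])[C@H]2CC1 | intermediate
32 | propargylic alcohol: 16 with its alkyne terminus bonded to C6 of (5aS,6S,7R,9aS)-2,2,5a,7-tetramethyldecahydro-1-benzoxepin-6-ol (6-OH cis to O1; same spatial arrangement as 6R in 33) | CC1=C(Cc2cc(O)ccc2OC)[C@]2(C)CCC[C@@](C)(C#C[C@@]3(O)[C@H](C)CC[C@@H]4OC(C)(C)CCC[C@@]43C)[C@H]2CC1 | intermediate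
33 | 4-methoxy-3-(decalinylmethyl)phenol with 4α-[2-((5aS,6R,7R,9aS)-6-hydroxy-2,2,5a,7-tetramethyldecahydro-1-benzoxepin-6-yl)ethyl] chain | CC1=C(Cc2cc(O)ccc2OC)[C@]2(C)CCC[C@@](C)(CC[C@@]3(O)[C@H](C)CC[C@@H]4OC(C)(C)CCC[C@@]43C)[C@H]2CC1 | intermediate
34 | corresponding 2-substituted 1,4-benzoquinone | CC1=C(CC2=CC(=O)C=CC2=O)[C@]2(C)CCC[C@@](C)(CC[C@@]3(O)[C@H](C)CC[C@@H]4OC(C)(C)CCC[C@@]43C)[C@H]2CC1 | intermediate
35 | corresponding 2-substituted hydroquinone | CC1=C(Cc2cc(O)ccc2O)[C@]2(C)CCC[C@@](C)(CC[C@@]3(O)[C@H](C)CC[C@@H]4OC(C)(C)CCC[C@@]43C)[C@H]2CC1 | intermediate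
36 | CNP0125037.3, hydroquinone bis(hydrogen sulfate) | CC1=C(Cc2cc(OS(=O)(=O)O)ccc2OS(=O)(=O)O)[C@]2(C)CCC[C@@](C)(CC[C@@]3(O)[C@H](C)CC[C@@H]4OC(C)(C)CCC[C@@]43C)[C@H]2CC1 | target

**Step count and risks**

Total step count: 22. Longest linear sequence: 15 steps (steps 1–11, then 19–22).

Most likely to fail, first: step 19. The ketone is flanked by a quaternary carbon and the facial preference (equatorial attack past the axial angular methyl versus axial attack past the ring oxygen) is not secure. Fallback, union one stage earlier on a differently shaped substrate: setting out from 16 (via 31) and enone 29, the same alkynylcerium adds 1,2 to the enone, where the ring-fusion methylene is free to sit axial and shield the oxepane face, giving enynol F5. Exhaustive hydrogenation (H2, Pd/C, EtOAc) of the alkyne and the ring alkene then comes back to the route at 33.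

Second: step 17. Seven-membered cationic ring closure may lose to elimination of the tertiary cation or to retro-aldol cleavage of the β-hydroxy ketone. Fallback, a radical–polar crossover closure on the alkene: setting out from 27, HF·pyridine frees the tertiary alcohol to give hydroxy acetate F1. Dehydration (Burgess reagent, benzene, 50 °C) gives alkene acetate F2 (drawn as the trisubstituted isomer; the 1,1-disubstituted isomer converges). Neutral transesterification (Ti(OiPr)4, MeOH, 60 °C) gives hydroxy alkene F3. Hydrogen-atom-transfer hydroalkoxylation (Co(salen), that is N,N′-bis(salicylidene)ethylenediamine cobalt, with N-fluoro-2,4,6-trimethylpyridinium triflate and PhSiH3 in PhCF3, rt) closes the oxepane and comes back at 29.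

Third: step 18. The C7 methyl center rests on convex-face delivery of hydrogen, and the two C7 epimers of 30 are close in energy, so equilibration cannot rescue a wrong result. Fallback, hydrogenate before the ring is closed: setting out from 27, H2 over Pd/C reduces the enone while the acetoxy group and the side chain, both on the upper face, leave only the lower face open, giving saturated keto acetate F4. The acid sequence of step 17 (HCl/MeOH, then CF3SO3H, kept short and cold to avoid enolisation) then closes the oxepane and comes back at 30.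

Further compounds
F1 | step 17 | (1S,2S)-2-(4-hydroxy-4-methylpentyl)-2,4-dimethyl-3-oxocyclohex-4-en-1-yl acetate | CC1=CC[C@H](OC(C)=O)[C@](C)(CCCC(C)(C)O)C1=O
F2 | step 17 | (1S,2S)-2,4-dimethyl-2-(4-methylpent-3-en-1-yl)-3-oxocyclohex-4-en-1-yl acetate | CC1=CC[C@H](OC(C)=O)[C@](C)(CCC=C(C)C)C1=O
F3 | step 17 | (5S,6S)-5-hydroxy-2,6-dimethyl-6-(4-methylpent-3-en-1-yl)cyclohex-2-en-1-one | CC1=CC[C@H](O)[C@](C)(CCC=C(C)C)C1=O
F4 | step 18 | (1S,2S,4R)-2,4-dimethyl-2-[4-methyl-4-(triethylsilyloxy)pentyl]-3-oxocyclohexyl acetate | C[C@@H]1CC[C@H](OC(C)=O)[C@](C)(CCCC(C)(C)O[Si](CC)(CC)CC)C1=O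
F5 | step 19 | enynol: 16 with its alkyne terminus bonded to C6 of (5aS,9aS)-2,2,5a,7-tetramethyl-2,3,4,5,5a,6,9,9a-octahydro-1-benzoxepin-6-ol (6-OH cis to O1) | CC1=C(Cc2cc(O)ccc2OC)[C@]2(C)CCC[C@@](C)(C#C[C@@]3(O)C(C)=CC[C@@H]4OC(C)(C)CCC[C@@]43C)[C@H]2CC1
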